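**Retrosynthetic overview**
1. The target comes by O-methylation from a hydroxy-methoxy-quinone. That quinone comes by carbonate methanolysis and air oxidation from a hexasubstituted phenol whose two adjacent ring oxygens are tied up as a cyclic carbonate.
2. The arene arises in the key step by a two-carbon ring expansion (4π opening of a cyclobutenone, 6π closure of the dienylketene). The precursor is an isomeric spiro cyclobutenone/alkylidene-dioxolanone.
3. The spiro compound comes from CO2 and a tertiary propargylic alcohol, itself made from a 3-ethynylindole and an indolyl methoxy cyclobutenedione. Both partners derive from 2-(1,1-dimethylallyl)indole, made by Madelung closure of an o-toluidide.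
4. Enabling feature: the quinone ring reads C(=O)–C(OMe)=C(indolyl)–C(=O)–C(O)=C(indolyl). The first four atoms are the carbon set of a squaric acid derivative whose two carbonyl carbons end up para. The last two are an alkyne carbon pair (one oxygenated, one indolyl-bearing) slotted between them.
5. Ring order: the two indole pyrrole rings, the purchased four-membered ring, the temporary dioxolanone ring, the six-membered ring grown from the four-membered one, then removal of the dioxolanone.

Key step: step 8

Assumption: 2,2-dimethylbut-3-enoic acid, 3,4-dichlorocyclobut-3-ene-1,2-dione and TIPS-EBX are taken as purchasable. The target has no stereocentre, and rotamers about the indolyl–quinone bonds are not specified, so all chiral intermediates are racemic.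
Abbreviation: Ar = 2-(2-methylbut-3-en-2-yl)-1H-indol-3-yl.

**Step 1**
Reactants: 1 2,2-dimethylbut-3-enoic acid; 2 2-methylaniline
Product: 4 2,2-dimethyl-N-(2-methylphenyl)but-3-enamide, via acid chloride 3 (not isolated)
Conditions: (COCl)2, cat. DMF, CH2Cl2, 0 °C to rt; then 2, Et3N, 0 °C to rt
Reagents that add atoms: none
Why: Acid chloride formation followed by Schotten–Baumann-type N-acylation, since the chloride is needed to drive the hindered quaternary acid onto the aniline.

**Step 2**
Reactants: 4 2,2-dimethyl-N-(2-methylphenyl)but-3-enamide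
Product: 6 2-(2-methylbut-3-en-2-yl)-1H-indole, via dilithiated amide 5 (not isolated)
Conditions: n-BuLi (3 equiv), THF, −20 °C to rt; aq NH4Cl
Reagents that add atoms: none
Why: Madelung indole synthesis in its organolithium variant, in which amidate-directed lateral lithiation of the methyl group, attack on the amide carbon and dehydration should follow the closely related tert-alkyl anilide cases, and the quaternary allylic carbon offers no competing acidic hydrogen.

**Step 3**
Reactants: 6 2-(2-methylbut-3-en-2-yl)-1H-indole; 7 3,4-dichlorocyclobut-3-ene-1,2-dione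
Product: 9 3-methoxy-4-Ar-cyclobut-3-ene-1,2-dione, via chloride 8 (not isolated)
Conditions: 7 (1.3 equiv), Et2O, 0 °C to rt; then MeOH, rt
Reagents that add atoms: methanol, CO
Why: Uncatalysed Friedel–Crafts-type addition–elimination of the nucleophilic indole C3 on the vinylogous acid chloride, then methanolysis of the second C–Cl, with the bulky 2-substituent and the excess of 7 holding back a second arylation.

**Step 4**
Reactants: 6 2-(2-methylbut-3-en-2-yl)-1H-indole; 10 1-[(triisopropylsilyl)ethynyl]-1,2-benziodoxol-3(1H)-one (TIPS-EBX)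
Product: 11 2-(2-methylbut-3-en-2-yl)-3-[(triisopropylsilyl)ethynyl]-1H-indole
Conditions: 10 (1.2 equiv), AuCl (5 mol %), Et2O, rt, dark
Reagents that add atoms: none
Why: Direct C3–H alkynylation of an N–H indole with an ethynylbenziodoxolone under catalysis by monovalent gold, where C2 is blocked and the slim alkyne should tolerate the neighbouring tert-alkyl group.

**Step 5**
Reactants: 11 2-(2-methylbut-3-en-2-yl)-3-[(triisopropylsilyl)ethynyl]-1H-indole
Product: 12 3-ethynyl-2-(2-methylbut-3-en-2-yl)-1H-indole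
Conditions: Bu4NF, wet THF, 0 °C; used at once
Reagents that add atoms: none
Why: Fluoride-induced protodesilylation of an alkynylsilane, which touches no other group in the molecule.

**Step 6**
Reactants: 9 3-methoxy-4-Ar-cyclobut-3-ene-1,2-dione; 12 3-ethynyl-2-(2-methylbut-3-en-2-yl)-1H-indole
Product: 15 (±)-4-hydroxy-2-methoxy-3-Ar-4-(Ar-ethynyl)cyclobut-2-en-1-one, via dilithio alkyne 13 (not isolated), via lithium indolide 14 (not isolated)
Conditions: 12, n-BuLi (2 equiv), THF, −78 to 0 °C; 9, LiN(SiMe3)2 (1 equiv), THF, −78 °C; mix at −78 °C, to −30 °C; aq NH4Cl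
Reagents that add atoms: none
Why: 1,2-Addition of a lithium acetylide to a cyclobutenedione, in which the nitrogen lone pair of 14 is conjugated through indole C2=C3 and the ring C=C with the carbonyl next to C–OMe (a vinylogous amidate, switched off), so the acetylide should take the carbonyl next to the Ar-bearing carbon (a vinylogous ester, Stork–Danheiser-type acceptor), and the racemic carbinol centre is erased in step 8.

**Step 7**
Reactants: 15 (±)-4-hydroxy-2-methoxy-3-Ar-4-(Ar-ethynyl)cyclobut-2-en-1-one
Product: 17 (±)-(8Z)-2-methoxy-3-Ar-8-(Ar-methylidene)-5,7-dioxaspiro[3.4]oct-2-ene-1,6-dione, via hydrogen carbonate 16 (not isolated)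
Conditions: CO2 (1 MPa), AgOAc (10 mol %), DBU (1 equiv), toluene, 25 °C, dark
Reagents that add atoms: carbon dioxide, O=C=O
Why: Silver-catalysed carboxylative cyclisation of a tertiary propargylic alcohol, where the carbonate oxygen of 16 adds anti and 5-exo-dig to the alkyne bound to monovalent silver, placing oxygen on the alkyne carbon next to the carbinol and giving, after protodemetalation, the Z-alkylidene (indolyl cis to the ring oxygen).

**Step 8**
Reactants: 17 (±)-(8Z)-2-methoxy-3-Ar-8-(Ar-methylidene)-5,7-dioxaspiro[3.4]oct-2-ene-1,6-dione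
Product: 20 6-hydroxy-5-methoxy-4,7-di-Ar-1,3-benzodioxol-2-one, via dienylketene 18 (not isolated), via cyclohexadienone 19 (not isolated)
Conditions: degassed toluene (0.01 M), 110 °C
Reagents that add atoms: none
Why: Heating should open the cyclobutenone by conrotatory 4π cleavage of the bond between the acyl carbon and the spiro carbon; the carbonate oxygen turns outward as donor substituents do, so the enol-carbonate carbon turns inward and the ketene of 18 lies next to the exocyclic C=CH(Ar) bond. The six-membered ring then closes by disrotatory 6π electrocyclisation between the ketene carbon and the CH(Ar) carbon, with the s-cis diene locked by the dioxolanone ring and the Z geometry of 17 keeping the bulky indolyl on the outside of the closing triene, and 19 enolises to phenol 20. The closest known reaction type is the Moore-type ring expansion of 4-alkenyl-4-oxycyclobutenones to hydroquinone derivatives. The only new stereocentre, CH(Ar) of 19, is lost at once on aromatisation, so no control is needed. The substitution pattern follows from connectivity rather than selectivity: the two alkyne-derived carbons enter between the two former squarate carbonyl carbons, which fixes the order O, OMe, Ar, O, O, Ar around the ring. A ketene opened the wrong way (oxygen inward) cannot lactonise because that oxygen is tied up as carbonate, so it should reclose to 17 and the productive channel should drain the equilibrium.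

**Step 9**
Reactants: 20 6-hydroxy-5-methoxy-4,7-di-Ar-1,3-benzodioxol-2-one
Product: 22 2-hydroxy-5-methoxy-3,6-di-Ar-cyclohexa-2,5-diene-1,4-dione, via benzenetriol 21 (not isolated)
Conditions: K2CO3 (3 equiv), MeOH, air, rt; then 1 M HCl
Reagents that add atoms: none
Why: Base-catalysed transesterification of the strained aryl carbonate followed by autoxidation of the very electron-rich benzenetriol to the hydroxyquinone, with methoxide exchange at the ring OMe being degenerate.

**Step 10**
Reactants: 22 2-hydroxy-5-methoxy-3,6-di-Ar-cyclohexa-2,5-diene-1,4-dione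
Product: 23 2,5-dimethoxy-3,6-di-Ar-cyclohexa-2,5-diene-1,4-dione (target)
Conditions: Me3SiCHN2 (2 equiv), toluene–MeOH 4:1, 0 °C
Reagents that add atoms: (trimethylsilyl)diazomethane, C[Si](C)(C)C=[N+]=[N-]
Why: O-Methylation of a vinylogous carboxylic acid by a diazoalkane, for which the indole N–H groups are too weakly acidic and the tetrasubstituted quinone C=C bonds too hindered to react.

**Compound list**
1 | 2,2-dimethylbut-3-enoic acid | C=CC(C)(C)C(=O)O | starting material
2 | 2-methylaniline | Cc1ccccc1N | starting material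
3 | 2,2-dimethylbut-3-enoyl chloride | C=CC(C)(C)C(=O)Cl | intermediate
4 | 2,2-dimethyl-N-(2-methylphenyl)but-3-enamide | C=CC(C)(C)C(=O)Nc1ccccc1C | intermediate
5 | N,C-dilithiated amide 4 | [Li+].[Li+].C=CC(C)(C)C(=O)[N-]c1ccccc1[CH2-] | intermediate
6 | 2-(2-methylbut-3-en-2-yl)-1H-indole | C=CC(C)(C)c1cc2ccccc2[nH]1 | intermediate
7 | 3,4-dichlorocyclobut-3-ene-1,2-dione | ClC1=C(Cl)C(=O)C1=O | starting material
8 | 3-chloro-4-Ar-cyclobut-3-ene-1,2-dione | ClC1=C(c2c(C(C)(C)C=C)[nH]c3ccccc23)C(=O)C1=O | intermediate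
9 | 3-methoxy-4-Ar-cyclobut-3-ene-1,2-dione | COC1=C(c2c(C(C)(C)C=C)[nH]c3ccccc23)C(=O)C1=O | intermediate
10 | 1-[(triisopropylsilyl)ethynyl]-1,2-benziodoxol-3(1H)-one | CC(C)[Si](C#CI1OC(=O)c2ccccc12)(C(C)C)C(C)C | starting material
11 | 2-(2-methylbut-3-en-2-yl)-3-[(triisopropylsilyl)ethynyl]-1H-indole | C=CC(C)(C)c1[nH]c2ccccc2c1C#C[Si](C(C)C)(C(C)C)C(C)C | intermediate
12 | 3-ethynyl-2-(2-methylbut-3-en-2-yl)-1H-indole | C=CC(C)(C)c1[nH]c2ccccc2c1C#C | intermediate
13 | N,C-dilithiated alkyne 12 | [Li+].[Li+].C=CC(C)(C)c1[n-]c2ccccc2c1C#[C-] | intermediate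
14 | lithium indolide of 9 | [Li+].COC1=C(c2c(C(C)(C)C=C)[n-]c3ccccc23)C(=O)C1=O | intermediate
15 | (±)-4-hydroxy-2-methoxy-3-Ar-4-(Ar-ethynyl)cyclobut-2-en-1-one | COC1=C(c2c(C(C)(C)C=C)[nH]c3ccccc23)C(O)(C#Cc2c(C(C)(C)C=C)[nH]c3ccccc23)C1=O | intermediate
16 | (±)-hydrogen carbonate of 15 (present as its DBU salt) | COC1=C(c2c(C(C)(C)C=C)[nH]c3ccccc23)C(OC(=O)O)(C#Cc2c(C(C)(C)C=C)[nH]c3ccccc23)C1=O | intermediate
17 | (±)-(8Z)-2-methoxy-3-Ar-8-(Ar-methylidene)-5,7-dioxaspiro[3.4]oct-2-ene-1,6-dione | COC1=C(c2c(C(C)(C)C=C)[nH]c3ccccc23)C4(OC(=O)O/C4=C\c2c(C(C)(C)C=C)[nH]c3ccccc23)C1=O | intermediate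
18 | dienylketene: 4-(1-Ar-2-methoxy-3-oxoprop-2-enylidene)-5-(Ar-methylidene)-1,3-dioxolan-2-one, ketene chain cis to the neighbouring exocyclic C=C | O=C=C(OC)/C(c2c(C(C)(C)C=C)[nH]c3ccccc23)=C1/OC(=O)O/C1=C\c2c(C(C)(C)C=C)[nH]c3ccccc23 | intermediate
19 | (±)-5-methoxy-4,7-di-Ar-1,3-benzodioxole-2,6(7H)-dione | O=C1OC2=C(O1)C(c3c(C(C)(C)C=C)[nH]c4ccccc34)C(=O)C(OC)=C2c3c(C(C)(C)C=C)[nH]c4ccccc34 | intermediate
20 | 6-hydroxy-5-methoxy-4,7-di-Ar-1,3-benzodioxol-2-one | O=C1Oc2c(-c3c(C(C)(C)C=C)[nH]c4ccccc34)c(OC)c(O)c(-c3c(C(C)(C)C=C)[nH]c4ccccc34)c2O1 | intermediate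
21 | 5-methoxy-3,6-di-Ar-benzene-1,2,4-triol | COc1c(O)c(-c2c(C(C)(C)C=C)[nH]c3ccccc23)c(O)c(O)c1-c4c(C(C)(C)C=C)[nH]c5ccccc45 | intermediate
22 | 2-hydroxy-5-methoxy-3,6-di-Ar-cyclohexa-2,5-diene-1,4-dione | COC1=C(c2c(C(C)(C)C=C)[nH]c3ccccc23)C(=O)C(O)=C(c2c(C(C)(C)C=C)[nH]c3ccccc23)C1=O | intermediate
23 | 2,5-dimethoxy-3,6-di-Ar-cyclohexa-2,5-diene-1,4-dione | C=CC(C)(C)c1[nH]c2ccccc2c1C1=C(OC)C(=O)C(c2c(C(C)(C)C=C)[nH]c3ccccc23)=C(OC)C1=O | target

**Total step count:** 10. **Longest linear sequence:** 9 (steps 1, 2, 4, 5, 6, 7, 8, 9, 10).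

**Steps most likely to fail**

**Step 6.**
- What may go wrong: If the hindered indolide is twisted out of conjugation, the electronic bias is lost and the acetylide may add at the carbonyl next to C–OMe. It may also displace methoxide by conjugate addition–elimination.
- Fallback (sets out from 9, comes back at 15): The carbonyl that proves more electrophilic is masked first, following the cyclobutenedione monoacetal tactic.
  - HC(OMe)3, cat. TsOH and MeOH should convert 9 into the monoacetal 3,4,4-trimethoxy-2-Ar-cyclobut-2-en-1-one F1.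
  - After N-deprotonation with LiN(SiMe3)2, the only remaining carbonyl, next to the Ar-bearing carbon, should take 13 to give 1-(Ar-ethynyl)-3,4,4-trimethoxy-2-Ar-cyclobut-2-en-1-ol F2.
  - Wet silica gel with oxalic acid in CH2Cl2 should unmask the ketone and rejoin the route at 15.

**Step 7.**
- What may go wrong: The indolyl-stabilised positive end of the silver-bound alkyne may favour 6-endo closure. The base may also open the four-membered ring before CO2 is captured.
- Fallback (sets out from 15, comes back at 22): The missing oxygen is brought in after the ring expansion.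
  - Semihydrogenation of 15 (H2, Pd on CaCO3 poisoned with Pb(OAc)2, quinoline) should give (±)-4-hydroxy-2-methoxy-3-Ar-4-[(Z)-2-Ar-ethenyl]cyclobut-2-en-1-one F3.
  - Heating in p-xylene at 138 °C should give 2-methoxy-3,6-di-Ar-benzene-1,4-diol F4.
  - Ag2O should oxidise this to 2-methoxy-3,6-di-Ar-cyclohexa-2,5-diene-1,4-dione F5.
  - Weitz–Scheffer epoxidation (t-BuOOH, DBU) of the only trisubstituted quinone C=C should give the (±)-5,6-epoxide F6.
  - Base-induced opening of the epoxide through the enolate next to it should deliver 22.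

**Step 8.**
- What may go wrong: The carbonate oxygen is a weaker donor than OH or OR, so outward rotation may be less favoured and the opening slower. At the higher temperature then needed, loss of CO2 or capture of the ketene by an indole N–H may take over.
- Fallback (sets out from 17, comes back at 22): The temporary ring is opened before heating.
  - MeOH with cat. DBU should turn 17 into the β-oxo carbonate (±)-1-(Ar-acetyl)-3-methoxy-4-oxo-2-Ar-cyclobut-2-en-1-yl methyl carbonate F7.
  - Me3SiOTf and Et3N should give its (Z)-trimethylsilyl enol ether F8, a freely rotating and more electron-rich 4-alkenyl group.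
  - Heating in toluene should give 4-hydroxy-3-methoxy-2,5-di-Ar-6-(trimethylsilyloxy)phenyl methyl carbonate F9.
  - The conditions of step 9 should convert F9 into 22.

**Further compounds**
F1 | step 6 | 3,4,4-trimethoxy-2-Ar-cyclobut-2-en-1-one | COC1=C(c2c(C(C)(C)C=C)[nH]c3ccccc23)C(=O)C1(OC)OC
F2 | step 6 | (±)-1-(Ar-ethynyl)-3,4,4-trimethoxy-2-Ar-cyclobut-2-en-1-ol | COC1=C(c2c(C(C)(C)C=C)[nH]c3ccccc23)C(O)(C#Cc2c(C(C)(C)C=C)[nH]c3ccccc23)C1(OC)OC
F3 | step 7 | (±)-4-hydroxy-2-methoxy-3-Ar-4-[(Z)-2-Ar-ethenyl]cyclobut-2-en-1-one | COC1=C(c2c(C(C)(C)C=C)[nH]c3ccccc23)C(O)(/C=C\c2c(C(C)(C)C=C)[nH]c3ccccc23)C1=O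
F4 | step 7 | 2-methoxy-3,6-di-Ar-benzene-1,4-diol | COc1c(O)c(-c2c(C(C)(C)C=C)[nH]c3ccccc23)cc(O)c1-c4c(C(C)(C)C=C)[nH]c5ccccc45
F5 | step 7 | 2-methoxy-3,6-di-Ar-cyclohexa-2,5-diene-1,4-dione | COC1=C(c2c(C(C)(C)C=C)[nH]c3ccccc23)C(=O)C=C(c2c(C(C)(C)C=C)[nH]c3ccccc23)C1=O
F6 | step 7 | (±)-5,6-epoxide of F5 | COC1=C(c2c(C(C)(C)C=C)[nH]c3ccccc23)C(=O)C4OC4(c2c(C(C)(C)C=C)[nH]c3ccccc23)C1=O
F7 | step 8 | (±)-1-(Ar-acetyl)-3-methoxy-4-oxo-2-Ar-cyclobut-2-en-1-yl methyl carbonate | COC(=O)OC1(C(=O)Cc2c(C(C)(C)C=C)[nH]c3ccccc23)C(c2c(C(C)(C)C=C)[nH]c3ccccc23)=C(OC)C1=O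
F8 | step 8 | (±)-(Z)-trimethylsilyl enol ether of F7 | COC(=O)OC1(/C(O[Si](C)(C)C)=C/c2c(C(C)(C)C=C)[nH]c3ccccc23)C(c2c(C(C)(C)C=C)[nH]c3ccccc23)=C(OC)C1=O
F9 | step 8 | 4-hydroxy-3-methoxy-2,5-di-Ar-6-(trimethylsilyloxy)phenyl methyl carbonate | COc1c(O)c(-c2c(C(C)(C)C=C)[nH]c3ccccc23)c(O[Si](C)(C)C)c(OC(=O)OC)c1-c4c(C(C)(C)C=C)[nH]c5ccccc45
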